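Ring A (C1–C2–C3–C4–C5–C10) bears its oxygen at C3 next to the C4 methyl, so it is read as the adduct of a 2-silyloxy diene (C1=C2–C3=C4) with the C5=C10 edge of a quinone that already holds the C5 methyl and the C8/C9 oxygens of ring B. The key step is a catalytic asymmetric Diels–Alder reaction of 2-methoxy-5-methylbenzoquinone with 4-silyloxy-2H-thiopyran, a locked cis-diene whose sulfur ties the future C4 methyl carbon to C1. It forms C4–C5 and C1–C10 at once, sets the C5 quaternary centre and, via the endo bicyclic adduct, the cis C4/C5 methyl pair; the bridge then steers the C3 reduction and is excised by Raney Ni.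

Key step: step 4

Numbering: eremophilane numbering is used for all intermediates (ring A = C1, C2, C3, C4, C5, C10; ring B = C5 to C10; C11–C13 = isopropylidene; C14 = methyl on C5; C15 = methyl on C4).

Remark: the binaphtholate is used as the enantiomer that leaves open the face leading to the adduct shown.

Step 1
Reactants: 1 tetrahydro-4H-thiopyran-4-one
Product: 2 2,3-dihydro-4H-thiopyran-4-one
Conditions: N-chlorosuccinimide, pyridine, CH2Cl2, 0 °C → rt
Reagents that add atoms: none
Why: S-chlorination and Pummerer-type α-chlorination of the sulfide followed by pyridine-mediated loss of HCl should give the vinylogous thioester (sulfide dehydrogenation).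

Step 2
Reactants: 2 2,3-dihydro-4H-thiopyran-4-one
Product: 3 4-(tert-butyldimethylsilyloxy)-2H-thiopyran
Conditions: TBSOTf, Et3N, CH2Cl2, 0 °C
Reagents that add atoms: tert-butyldimethylsilyl trifluoromethanesulfonate, CC(C)(C)[Si](C)(C)OS(=O)(=O)C(F)(F)F
Why: Soft enolisation (silyl triflate and amine) at the only enolisable α-carbon gives the cross-conjugated silyl dienol ether, i.e. the cyclic 2-silyloxy diene.

Step 3
Reactants: 4 2-methoxy-5-methylphenol
Product: 5 2-methoxy-5-methyl-1,4-benzoquinone
Conditions: potassium nitrosodisulfonate ON(SO3K)2, KH2PO4, H2O/acetone, rt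
Reagents that add atoms: potassium nitrosodisulfonate, [O]N(S(=O)(=O)[O-])S(=O)(=O)[O-].[K+].[K+]
Why: Teuber oxidation: the nitroxyl radical oxidises the phenol at its free para position to the p-quinone.

Step 4
Reactants: 3 4-(tert-butyldimethylsilyloxy)-2H-thiopyran; 5 2-methoxy-5-methyl-1,4-benzoquinone
Product: 7 1,15-epithio-8-methoxy-11,12,13-trinoreremophil-7-ene-3,6,9-trione (endo adduct; C14 and H-10 syn to the S–C15 bridge), via silyl enol ether cycloadduct 6 (not isolated)
Conditions: BINOL–TiCl2 (C20H12O2TiCl2, 20 mol%, enantiomer chosen for cycloadduct 6), 4 Å MS, CH2Cl2/toluene, −40 → 0 °C; then HF (aq.), MeCN, 0 °C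
Reagents that add atoms: none
Why: Normal-demand Diels–Alder reaction: the diene of 3 (thiopyran C3=C4–C5=C6) adds suprafacially to the methyl-bearing double bond of 5 through a concerted, asynchronous transition state in which the bond from thiopyran C3 (future C4) to the methyl-bearing quinone carbon (future C5) is the more advanced, and HF then unmasks the C3 ketone; the closest known reaction types are Lewis-acid-catalysed quinone Diels–Alder reactions of 2-silyloxy dienes and cycloadditions of 2H-thiopyrans as cis-diene equivalents. Ring A (C1–C2–C3–C4–C5–C10) closes in the [4+2] mode, and because the diene is cyclic the same event creates the 2-thiabicyclo[2.2.2]octene cage in which sulfur and C15 bridge C1 and C4. C5 and C10 are formed cis by the suprafacial addition to the quinone, C1 and C4 are bridgeheads whose configuration follows from the face of the diene that is attacked, and the endo transition state (ring B under the diene) turns the C5 methyl towards the S–C15 bridge, which is what makes C14 and C15 cis once the sulfur is removed. The absolute configuration is controlled by the C2-symmetric binaphtholate on tetravalent titanium, which binds the quinone in a two-point fashion and leaves one face of the reacting double bond open. The step needs site selectivity (methyl- versus methoxy-substituted double bond), regioselectivity and endo selectivity: the methoxy group deactivates its own double bond, chelation of titanium between the methoxy oxygen and the adjacent carbonyl (future C9=O) makes the methyl-bearing carbon the electrophilic β-terminus, both donors of the diene (ring sulfur on one terminus, silyloxy on the inner carbon) place the largest HOMO coefficient on thiopyran C3, and secondary orbital overlap with the ene-dione favours endo.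

Step 5
Reactants: 7 1,15-epithio-8-methoxy-11,12,13-trinoreremophil-7-ene-3,6,9-trione
Product: 9 (3R)-1,15-epithio-3,9-dihydroxy-11,12,13-trinoreremophil-6-en-8-one (C9 carbinol as either epimer), via sulfur-bridged triol 8 (not isolated)
Conditions: LiAlH4, THF, −78 → 0 °C; then 2 M HCl, THF, rt
Reagents that add atoms: water, O
Why: Hydride reduces all three ketones, attacking C3=O from the face syn to the S–C15 bridge because the other face is blocked by the endo ring-B carbon C6 (this sets the C3 carbinol trans to C15), and aqueous acid then effects a Stork–Danheiser-type transposition (ionisation of the vinylogous hemiacetal at C6, hydrolysis of the methyl enol ether) to the C6=C7–C8=O enone.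

Step 6
Reactants: 9 (3R)-1,15-epithio-3,9-dihydroxy-11,12,13-trinoreremophil-6-en-8-one
Product: 10 (3R,4R,5R,10S)-3,9-dihydroxy-11,12,13-trinoreremophilan-8-one (C9 carbinol as either epimer)
Conditions: Raney Ni (W-2), H2 (1 atm), EtOH, rt
Reagents that add atoms: none
Why: Reductive desulfurization on Raney Ni cleaves both C–S bonds, turning C15 into the C4 methyl and C1 into CH2 without touching the C4 stereocentre, and the same catalyst hydrogenates the disubstituted enone double bond C6=C7.

Step 7
Reactants: 10 (3R,4R,5R,10S)-3,9-dihydroxy-11,12,13-trinoreremophilan-8-one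
Product: 11 (3R,4R,5R)-3,9-dihydroxy-11,12,13-trinoreremophil-9-en-8-one (diosphenol)
Conditions: Cu(OAc)2 (2.2 equiv), MeOH, 50 °C
Reagents that add atoms: none
Why: Divalent copper oxidises α-ketols selectively to 1,2-diones (acyloin oxidation) while the isolated C3 carbinol is untouched, and the 8,9-dione enolises towards the ring-fusion carbon C10 to the tetrasubstituted diosphenol, which erases the C9 and C10 stereocentres.

Step 8
Reactants: 11 (3R,4R,5R)-3,9-dihydroxy-11,12,13-trinoreremophil-9-en-8-one
Product: 12 (3R,4R,5R)-9-(tert-butyldimethylsilyloxy)-3-hydroxy-11,12,13-trinoreremophil-9-en-8-one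
Conditions: TBSCl (1.05 equiv), Et3N, CH2Cl2, 0 °C
Reagents that add atoms: tert-butyldimethylsilyl chloride, CC(C)(C)[Si](C)(C)Cl
Why: Chemoselective O-silylation: the acidic enol hydroxyl of the diosphenol reacts through its ammonium enolate far faster than the hindered secondary C3 alcohol.

Step 9
Reactants: 12 (3R,4R,5R)-9-(tert-butyldimethylsilyloxy)-3-hydroxy-11,12,13-trinoreremophil-9-en-8-one
Product: 13 (3R,4R,5R)-9-(tert-butyldimethylsilyloxy)-3,11-dihydroxyeremophil-9-en-8-one (C7 as either epimer)
Conditions: LDA (2.3 equiv), THF, −78 °C; ZnCl2; acetone, −78 → −40 °C; aq. NH4Cl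
Reagents that add atoms: acetone, CC(C)=O
Why: After deprotonation of the C3 hydroxyl, kinetic deprotonation at the α'-carbon C7 and transmetalation to zinc allow a directed aldol addition to acetone that brings in C11–C13 while retro-aldol and proton transfer are suppressed (the new C7 centre is removed later).

Step 10
Reactants: 14 tert-butyldimethyl(prop-2-yn-1-yloxy)silane
Product: 15 tert-butyl 4-(tert-butyldimethylsilyloxy)but-2-ynoate
Conditions: n-BuLi, THF, −78 °C; Boc2O, −78 → 0 °C
Reagents that add atoms: di-tert-butyl dicarbonate, CC(C)(C)OC(=O)OC(=O)OC(C)(C)C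
Why: Deprotonation of the terminal alkyne and acylation of the acetylide by the dicarbonate gives the tert-butyl ynoate (alkoxycarbonylation).

Step 11
Reactants: 15 tert-butyl 4-(tert-butyldimethylsilyloxy)but-2-ynoate
Product: 16 tert-butyl (Z)-4-(tert-butyldimethylsilyloxy)-3-methylbut-2-enoate
Conditions: Me2CuLi (from MeLi and CuI), THF, −78 °C; MeOH then aq. NH4Cl at −78 °C
Reagents that add atoms: lithium dimethylcuprate, [Li+].C[Cu-]C
Why: Syn carbocupration (conjugate addition) of the ynoate and protonation of the vinylcopper at low temperature with retention put methyl and hydrogen cis, so that the CH2O group and the ester are cis (Z).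

Step 12
Reactants: 16 tert-butyl (Z)-4-(tert-butyldimethylsilyloxy)-3-methylbut-2-enoate
Product: 17 tert-butyl (Z)-4-hydroxy-3-methylbut-2-enoate
Conditions: HF·pyridine, THF, 0 °C; used at once
Reagents that add atoms: none
Why: Fluoride-mediated desilylation under cold, weakly acidic conditions frees the primary alcohol while the bulky tert-butyl ester retards lactonisation of the Z-hydroxy ester.

Step 13
Reactants: 17 tert-butyl (Z)-4-hydroxy-3-methylbut-2-enoate; 18 angelic acid [(Z)-2-methylbut-2-enoic acid]
Product: 19 tert-butyl (Z)-3-methyl-4-{[(Z)-2-methylbut-2-enoyl]oxy}but-2-enoate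
Conditions: PPh3, DIAD, THF, 0 °C → rt
Reagents that add atoms: none
Why: Mitsunobu esterification: the angelate anion displaces the primary alkoxyphosphonium group (SN2), so the acid is never activated as an acyl electrophile and its Z geometry should be preserved.

Step 14
Reactants: 19 tert-butyl (Z)-3-methyl-4-{[(Z)-2-methylbut-2-enoyl]oxy}but-2-enoate
Product: 20 (Z)-3-methyl-4-{[(Z)-2-methylbut-2-enoyl]oxy}but-2-enoic acid
Conditions: TFA/CH2Cl2 (1:4), 0 °C → rt
Reagents that add atoms: none
Why: Acidolysis of the tert-butyl ester (E1 loss of isobutene) frees the carboxylic acid without touching the two conjugated esters.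

Step 15
Reactants: 13 (3R,4R,5R)-9-(tert-butyldimethylsilyloxy)-3,11-dihydroxyeremophil-9-en-8-one; 20 (Z)-3-methyl-4-{[(Z)-2-methylbut-2-enoyl]oxy}but-2-enoic acid
Product: 22 (3R,4R,5R)-9-(tert-butyldimethylsilyloxy)-11-hydroxy-8-oxoeremophil-9-en-3-yl (Z)-3-methyl-4-{[(Z)-2-methylbut-2-enoyl]oxy}but-2-enoate, via acid chloride 21 (not isolated)
Conditions: 20, 1-chloro-N,N,2-trimethylprop-1-enylamine, CH2Cl2, 0 °C; then 13, pyridine, DMAP (5 mol%), 0 °C → rt
Reagents that add atoms: none
Why: The α-chloroenamine forms the acid chloride under neutral conditions and pyridine-mediated acylation then esterifies the secondary C3 hydroxyl with retention, the tertiary C11 hydroxyl and the silyl enol ether being unreactive (acyl chloride esterification).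

Step 16
Reactants: 22 (3R,4R,5R)-9-(tert-butyldimethylsilyloxy)-11-hydroxy-8-oxoeremophil-9-en-3-yl (Z)-3-methyl-4-{[(Z)-2-methylbut-2-enoyl]oxy}but-2-enoate
Product: 24 (3R,4R,5R)-9-(tert-butyldimethylsilyloxy)-8-oxoeremophila-7(11),9-dien-3-yl (Z)-3-methyl-4-{[(Z)-2-methylbut-2-enoyl]oxy}but-2-enoate, via tertiary mesylate 23 (not isolated)
Conditions: MsCl (3 equiv), Et3N (8 equiv), CH2Cl2, 0 °C → rt
Reagents that add atoms: none
Why: Sulfene-mediated mesylation of the tertiary aldol hydroxyl and E1cB elimination through the C8 enolate give the conjugated, tetrasubstituted C7=C11 alkene (aldol dehydration), which removes the C7 stereocentre.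

Step 17
Reactants: 24 (3R,4R,5R)-9-(tert-butyldimethylsilyloxy)-8-oxoeremophila-7(11),9-dien-3-yl (Z)-3-methyl-4-{[(Z)-2-methylbut-2-enoyl]oxy}but-2-enoate
Product: 25 (3R,4R,5R)-9-hydroxy-8-oxoeremophila-7(11),9-dien-3-yl (Z)-3-methyl-4-{[(Z)-2-methylbut-2-enoyl]oxy}but-2-enoate (target)
Conditions: HF·pyridine, pyridine/THF, 0 °C
Reagents that add atoms: none
Why: Fluoride cleaves the Si–O bond of the silyl enol ether and releases the diosphenol under conditions that leave both esters and the alkene geometries intact (desilylation).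

Compound list
1 | tetrahydro-4H-thiopyran-4-one | O=C1CCSCC1 | starting material
2 | 2,3-dihydro-4H-thiopyran-4-one | O=C1CCSC=C1 | intermediate
3 | 4-(tert-butyldimethylsilyloxy)-2H-thiopyran | CC(C)(C)[Si](C)(C)OC1=CCSC=C1 | intermediate
4 | 2-methoxy-5-methylphenol | COc1ccc(C)cc1O | starting material
5 | 2-methoxy-5-methyl-1,4-benzoquinone | COC1=CC(=O)C(C)=CC1=O | intermediate
6 | silyl enol ether cycloadduct: 3-(tert-butyldimethylsilyloxy)-1,15-epithio-8-methoxy-11,12,13-trinoreremophila-2,7-diene-6,9-dione, endo, C14 and H-10 syn to the S–C15 bridge | C[C@]12C(=O)C=C(OC)C(=O)[C@H]1[C@@H]3SC[C@H]2C(O[Si](C)(C)C(C)(C)C)=C3 | intermediate (not isolated)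
7 | 1,15-epithio-8-methoxy-11,12,13-trinoreremophil-7-ene-3,6,9-trione | C[C@]12C(=O)C=C(OC)C(=O)[C@H]1[C@@H]3SC[C@H]2C(=O)C3 | intermediate
8 | sulfur-bridged triol: (3R)-1,15-epithio-8-methoxy-11,12,13-trinoreremophil-7-ene-3,6,9-triol, C6 and C9 carbinols as formed (inconsequential) | C[C@]12C(O)C=C(OC)C(O)[C@H]1[C@@H]3SC[C@H]2[C@H](O)C3 | intermediate (not isolated)
9 | (3R)-1,15-epithio-3,9-dihydroxy-11,12,13-trinoreremophil-6-en-8-one, C9 carbinol as either epimer | C[C@]12C=CC(=O)C(O)[C@H]1[C@@H]3SC[C@H]2[C@H](O)C3 | intermediate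
10 | (3R,4R,5R,10S)-3,9-dihydroxy-11,12,13-trinoreremophilan-8-one, C9 carbinol as either epimer | O[C@@H]1CC[C@@H]2C(O)C(=O)CC[C@]2(C)[C@H]1C | intermediate
11 | (3R,4R,5R)-3,9-dihydroxy-11,12,13-trinoreremophil-9-en-8-one | O[C@@H]1CCC2=C(O)C(=O)CC[C@]2(C)[C@H]1C | intermediate
12 | (3R,4R,5R)-9-(tert-butyldimethylsilyloxy)-3-hydroxy-11,12,13-trinoreremophil-9-en-8-one | O[C@@H]1CCC2=C(O[Si](C)(C)C(C)(C)C)C(=O)CC[C@]2(C)[C@H]1C | intermediate
13 | (3R,4R,5R)-9-(tert-butyldimethylsilyloxy)-3,11-dihydroxyeremophil-9-en-8-one, C7 as either epimer | O[C@@H]1CCC2=C(O[Si](C)(C)C(C)(C)C)C(=O)C(C(C)(C)O)C[C@]2(C)[C@H]1C | intermediate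
14 | tert-butyldimethyl(prop-2-yn-1-yloxy)silane | C#CCO[Si](C)(C)C(C)(C)C | starting material
15 | tert-butyl 4-(tert-butyldimethylsilyloxy)but-2-ynoate | CC(C)(C)OC(=O)C#CCO[Si](C)(C)C(C)(C)C | intermediate
16 | tert-butyl (Z)-4-(tert-butyldimethylsilyloxy)-3-methylbut-2-enoate | CC(C)(C)OC(=O)/C=C(/C)CO[Si](C)(C)C(C)(C)C | intermediate
17 | tert-butyl (Z)-4-hydroxy-3-methylbut-2-enoate | CC(C)(C)OC(=O)/C=C(/C)CO | intermediate
18 | angelic acid, (Z)-2-methylbut-2-enoic acid | C/C=C(/C)C(=O)O | starting material
19 | tert-butyl (Z)-3-methyl-4-{[(Z)-2-methylbut-2-enoyl]oxy}but-2-enoate | C/C=C(/C)C(=O)OC/C(C)=C\C(=O)OC(C)(C)C | intermediate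
20 | (Z)-3-methyl-4-{[(Z)-2-methylbut-2-enoyl]oxy}but-2-enoic acid | C/C=C(/C)C(=O)OC/C(C)=C\C(=O)O | intermediate
21 | (Z)-3-methyl-4-{[(Z)-2-methylbut-2-enoyl]oxy}but-2-enoyl chloride | C/C=C(/C)C(=O)OC/C(C)=C\C(Cl)=O | intermediate (not isolated)
22 | (3R,4R,5R)-9-(tert-butyldimethylsilyloxy)-11-hydroxy-8-oxoeremophil-9-en-3-yl (Z)-3-methyl-4-{[(Z)-2-methylbut-2-enoyl]oxy}but-2-enoate, C7 as either epimer | C/C=C(/C)C(=O)OC/C(C)=C\C(=O)O[C@@H]1CCC2=C(O[Si](C)(C)C(C)(C)C)C(=O)C(C(C)(C)O)C[C@]2(C)[C@H]1C | intermediate
23 | C11 methanesulfonate of 22 | C/C=C(/C)C(=O)OC/C(C)=C\C(=O)O[C@@H]1CCC2=C(O[Si](C)(C)C(C)(C)C)C(=O)C(C(C)(C)OS(C)(=O)=O)C[C@]2(C)[C@H]1C | intermediate (not isolated)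
24 | (3R,4R,5R)-9-(tert-butyldimethylsilyloxy)-8-oxoeremophila-7(11),9-dien-3-yl (Z)-3-methyl-4-{[(Z)-2-methylbut-2-enoyl]oxy}but-2-enoate | C/C=C(/C)C(=O)OC/C(C)=C\C(=O)O[C@@H]1CCC2=C(O[Si](C)(C)C(C)(C)C)C(=O)C(=C(C)C)C[C@]2(C)[C@H]1C | intermediate
25 | (3R,4R,5R)-9-hydroxy-8-oxoeremophila-7(11),9-dien-3-yl (Z)-3-methyl-4-{[(Z)-2-methylbut-2-enoyl]oxy}but-2-enoate | C/C=C(/C)C(=O)OC/C(C)=C\C(=O)O[C@@H]1CCC2=C(O)C(=O)C(=C(C)C)C[C@]2(C)[C@H]1C | target

Total step count: 17. Longest linear sequence: 11 steps (steps 1, 2, 4, 5, 6, 7, 8, 9, 15, 16, 17); steps 3 and 10–14 are side branches.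

Steps most likely to fail

Step 4. The chiral titanium Lewis acid may fail to give useful enantio- or regiocontrol, for example through competitive binding to the thioether or desilylation of the diene before cycloaddition. Fallback: starting from 3 and 5, the cycloaddition is run without catalyst (toluene, 60 °C, then HF in MeCN), where the intrinsic polarisation of the methoxyquinone and of the diene should still direct the same regiochemistry and the endo mode. This gives 7 as the racemate, that is, together with the antipodal triketone F2, formed through the antipodal silyl enol ether cycloadduct F1. Preparative chromatography on an amylose tris(3,5-dimethylphenylcarbamate) chiral stationary phase then separates the enantiomers, and the route is rejoined at 7.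

Step 6. On the nickel surface the C8 ketone may be over-reduced, or saturation of C6=C7 may be incomplete, while the C–S bonds are being cleaved. Fallback: starting from 7, the LiAlH4 reduction of step 5 is worked up with aqueous NaOH instead of acid so that triol 8 is isolated. Raney Ni in EtOH is then applied to 8, which has no carbonyl group and no conjugated alkene, to give the sulfur-free triol methyl enol ether F3. Treatment with 1 M HCl in THF effects the same transposition as in step 5 and gives the sulfur-free 3,9-dihydroxy-6-en-8-one F4. Hydrogenation over Pd/C (H2, EtOAc) saturates C6=C7 selectively, and the route is rejoined at 10.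

Step 15. Activation of the Z-configured acid 20 may lead to γ-deprotonation to a vinylketene or to cyclisation onto the neighbouring acyloxy group, with scrambling of the alkene geometry or loss of the angelate. Fallback: starting from 13, the side chain is built in two stages so that the angelate is introduced as a nucleophile. Commercial 4-methylfuran-2(5H)-one is opened with SOCl2 and catalytic ZnCl2 to (Z)-4-chloro-3-methylbut-2-enoyl chloride F5, whose Z geometry is fixed by the ring. Acylation of 13 with it (pyridine, CH2Cl2, 0 °C) gives the chloro ester F6. Displacement of the allylic chloride with caesium angelate (from 18 and Cs2CO3; NaI cat., DMF, rt) gives 22, where the route is rejoined.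

Further compounds
F1 | step 4 | antipode of silyl enol ether cycloadduct 6 | C[C@@]12C(=O)C=C(OC)C(=O)[C@@H]1[C@H]3SC[C@@H]2C(O[Si](C)(C)C(C)(C)C)=C3
F2 | step 4 | antipode of triketone 7 | C[C@@]12C(=O)C=C(OC)C(=O)[C@@H]1[C@H]3SC[C@@H]2C(=O)C3
F3 | step 6 | (3R,4R,5R,10S)-8-methoxy-11,12,13-trinoreremophil-7-ene-3,6,9-triol | C[C@H]1[C@H](O)CC[C@@H]2C(O)C(OC)=CC(O)[C@]12C
F4 | step 6 | (3R,4R,5R,10S)-3,9-dihydroxy-11,12,13-trinoreremophil-6-en-8-one | C[C@H]1[C@H](O)CC[C@@H]2C(O)C(=O)C=C[C@]12C
F5 | step 15 | (Z)-4-chloro-3-methylbut-2-enoyl chloride | ClC/C(C)=C\C(Cl)=O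
F6 | step 15 | (3R,4R,5R)-9-(tert-butyldimethylsilyloxy)-11-hydroxy-8-oxoeremophil-9-en-3-yl (Z)-4-chloro-3-methylbut-2-enoate | ClC/C(C)=C\C(=O)O[C@@H]1CCC2=C(O[Si](C)(C)C(C)(C)C)C(=O)C(C(C)(C)O)C[C@]2(C)[C@H]1C
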